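5 questions stood against 4 flasks, and I went at them with one clock: how long the partner stays strong enough to couple.

    partner → decomposed reagent (k1 = 0.011 s⁻¹)
    2 starting material → side product B (k2 = 0.32 M⁻¹ s⁻¹)
    starting material → side product A (k3 = 7.6 × 10⁻⁴ s⁻¹)
    target ⇌ isomer of the product (K4 = 0.35, k4 = 0.0012 s⁻¹)
    starting material + partner → target (k5 = 0.77 M⁻¹ s⁻¹)

| flask | starting material | partner | time | remark |
|---|---|---|---|---|
| maple | 20 mM | 3.00 equiv | 50 min | a closed flask charged with all of it at once and left for 50 min |
| cedar | 20 mM | 3.00 equiv |  | a single well-mixed tank run continuously and read at steady state, 50 min in it on average |
| elm | 20 mM (fed, over 25.0 min) | 3.00 equiv | 50 min | a stirred flask in which starting material is dosed at a steady rate over 25.0 min without added volume, worked up at 50 min |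
| alder | 20 mM | 3.00 equiv (fed, over 25.0 min) | 50 min | a stirred flask in which partner is dosed at a steady rate over 25.0 min without added volume, worked up at 50 min |

1. the set-up with the highest share of target in all that became target or side product A or side product B or isomer of the product, at the outlet or at the end ("none" if the first two lie within 2 percentage points) (maple / cedar / elm / alder / none)
2. share of target in all that became target or side product A or side product B or isomer of the product, at the outlet or at the end, maple
3. share of target in all that became target or side product A or side product B or isomer of the product, at the outlet or at the end, cedar
4. share of target in all that became target or side product A or side product B or isomer of the product, at the outlet or at the end, elm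
5. share of target in all that became target or side product A or side product B or isomer of the product, at the outlet or at the end, alder

- percentages count the starting material that a species holds: one side product B counts as two
- a doubled species enters its step squared and goes two at a time
- the stated concentrations are those of everything mixed, before any reaction; amounts are the same in each set-up
- the feed brings no volume worth counting
- run time (maple): 50 min

I began with the coupling by itself in maple: there target was the one product, a share of 100 per cent.

Then I added the decay of the partner. Starting material sees a pseudo-first-order constant, the coupling constant times the partner, and since the partner, counted by decay alone, falls exponentially, that constant integrates in closed form to a reach, the natural logarithm of the fall in starting material that coupling can bring over the partner's life: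

reach = 0.77 M⁻¹ s⁻¹ × 60.0 mM / 0.011 s⁻¹ = 4.20

A portion entering later meets a reach shrunk by the same exponential, so the reach falls to one at

window = ln(reach) / 0.011 s⁻¹ = 2.17 min

This coupling window, the time after mixing at which the remaining reach of the partner has fallen to one, counting decay alone, was my clock. Maple's charge enters at the start, inside the window, and by this reckoning its reach leaves 1.50% uncoupled, with the partner used in coupling not counted and no loss added. With coupling still the one route in the reckoning, the share in maple stayed at 100 per cent. Elm's feed lasts longer than the window, so I gave coupling 8.70% of the feed.

Next came the two losses of starting material. At maple's opening, the constants per starting material were 0.0462 s⁻¹ for coupling, 0.0128 s⁻¹ for the doubled step and 7.6 × 10⁻⁴ s⁻¹ for side product A. I held those opening values through the run as an estimate, which took the share to 77.3%.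

Last came the isomer. Target and isomer of the product relax in 3.60 min, much sooner than the 50 min of the run, so target keeps 74.1% of the pair.

My reckoning gave maple 57.3% and elm 6.44%. I did not reckon cedar or alder.

The forecast named maple, with 59% for maple, 28.7% for cedar, 9.5% for elm and 19% for alder, on the ground that “coupling outruns both dimerisation and partner decay”.

The simulation gave maple as best, with 59.5%, then 28.7% for cedar, 7.77% for elm and 15.3% for alder. In elm, target and isomer of the product together held 10.3% of the charge at the end, beside the 8.70% of the feed that my window of 2.17 min had given to coupling.

On the neighbour, elm with 7.50 equiv of partner, the window became 3.56 min: 2.50 times the partner lengthened it 1.64 times. That gave a share of 10.6%, and the simulation gave 11.8%.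

(The rate constants come from no measurement; the rest is arithmetic.)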